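Monday's and Wednesday's runs stand here beside the new flask, with what is asked of it.

in all of them: protic impurity 0.0153 M; free catalyst 0.51 mM

| run | starting material | remark | time |
|---|---|---|---|
| Wednesday's | 0.025 M | run made earlier |  |
| Monday's | 0.10 M | run made earlier |  |
| flask | 0.051 M |  | 15 d |

| run | time / d | target / % | isomer of the product / % |
|---|---|---|---|
| Wednesday's | 1.04 | 32.6 | 21.8 |
| Wednesday's | 1.67 | 29.1 | 24.8 |
| Wednesday's | 2.50 | 27.3 | 25.3 |
| Wednesday's | 4.00 | 24.9 | 24.4 |
| Wednesday's | 8.00 | 19.7 | 23.8 |
| Wednesday's | 12.0 | 19.4 | 22.9 |
| Monday's | 0.833 | 34.4 | 20.4 |
| Monday's | 2.50 | 28.6 | 25.9 |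
| Monday's | 4.00 | 28.2 | 25.7 |
| Monday's | 6.00 | 28.8 | 25.7 |
| Monday's | 10.0 | 28.0 | 25.4 |
| Monday's | 12.0 | 28.3 | 26.4 |

(standard deviation of a reading: 0.5 percentage points)

1. share of target in target plus isomer of the product at 3.0 min
2. share of target in target plus isomer of the product at 4.0 h
3. share of target in target plus isomer of the product at 15 d

- the analysis behind the earlier runs scatters by 0.5 percentage points, standard deviation

**Fraction left.** Monday's last reading puts the target at 51.7 % of target plus isomer of the product. I read this plateau as thermodynamic control and the early surplus of target as kinetic control. I follow the excess, the distance of the share above the plateau, as a fraction of the distance from a start of pure target, and that pure start is my assumption. Monday's first reading, a share of 62.8 %, leaves 22.9 % of the excess at 0.833 d. That gives the excess half-life 0.391 d, the time in which the excess halves.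

**Early shares.** At 4.0 h the fraction left is 74.4 %, so I put the flask's share at 87.7 %. At 3.0 min the same rule puts the flask's share at 99.8 %.

**Weak link.** The excess half-life is far shorter than 15 d, so I expect the excess to have faded by then, but Monday's plateau need not be the flask's. Monday's run charged protic impurity at 0.153 of the starting material and Wednesday's at 0.612, and Wednesday's last share reads 45.9 %. The flask stands at 0.300, so I interpolate linearly in that ratio and commit to 49.9 %.

**The forecast.** The forecast says 98 %, 86 % and 52 %, a little off my numbers at each time. Its early share rests on “nearly 100% target at time zero”.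

**The result.** The flask gives 94.8 %, 84.3 % and 49.0 %, and its share at 3.0 min lies below mine.

    starting material + protic impurity → quenched substrate (k = 0.690 M⁻¹ h⁻¹)
    starting material + free catalyst ⇌ target + free catalyst, rate k2*[starting material]*[free catalyst] forward; the back reaction follows from the equilibrium constant (K = 0.910, k = 760 M⁻¹ h⁻¹)
    isomer of the product + free catalyst ⇌ starting material + free catalyst, rate k3*[free catalyst]*[isomer of the product] forward; the back reaction follows from the equilibrium constant (k = 48.0 M⁻¹ h⁻¹)
    target + free catalyst ⇌ isomer of the product + free catalyst, rate k4*[free catalyst]*[target] forward; the back reaction follows from the equilibrium constant (K = 0.940, k = 56.0 M⁻¹ h⁻¹)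
    2 free catalyst → spent catalyst B (k = 5.50 M⁻¹ h⁻¹)
    free catalyst → spent catalyst A (k = 0.0210 h⁻¹)

**Excess again.** From 3.0 min to 4.0 h the flask's excess over Monday's plateau falls to 75.6 % of itself, where my half-life says 74.7 %, and the neighbour charged with 0.20 M of starting material falls to 75.8 %. In the flask the half-life of isomer of the product by the forward step to starting material alone, the other concentrations as charged, is 1.2 d, short against 15 d, but at 15 d, with free catalyst at 0.0411 % of its charge, the relaxation half-life of starting material and target by their step alone, both ways together, is 86.4 d.

The earlier runs and the new flask are simulated from invented constants; the scatter is artificial.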